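**Strategy**

Everything rests on cutting the bond between C2 of the 4-pyranone ring C of the non-acacetin flavone unit and C1' of its methoxyphenylene ring B. The key step exploits the C2–H of an intact 5,7-dioxygenated chromone, the vinylic hydrogen next to ring oxygen O1 and beta to the C4 carbonyl: magnesium chloride-assisted C–H zincation there, followed by Negishi coupling with a hindered aryl bromide, joins the halves and completes the biflavone skeleton in one operation, with no halogen on the chromone and no later change of oxidation level. Its precursors are 5,7-bis(benzyloxy)chromone and an 8-(2-bromo-5-methoxyphenyl) derivative of di-O-benzylacacetin; hydrogenolysis then ends the route.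

Key step: step 5

Remark: the target has no stereocentre, and its tri-ortho-substituted C8–C2' biaryl axis carries no descriptor, so the axis is formed without control. Compounds 1, 4 and 6 are taken as catalogue materials.

**Route**

Step 1
Reactants: 1 acacetin (5,7-dihydroxy-2-(4-methoxyphenyl)-4H-chromen-4-one)
Product: 2 5,7-bis(benzyloxy)-2-(4-methoxyphenyl)-4H-chromen-4-one
Conditions: BnBr (3 equiv), K2CO3 (4 equiv), Bu4NI (cat.), DMF, 80 °C
Reagents that add atoms: benzyl bromide, BrCc1ccccc1
Why: Williamson etherification; the 7-OH should react readily and the hydrogen-bonded 5-OH under forcing conditions with excess halide in DMF.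

Step 2
Reactants: 2 5,7-bis(benzyloxy)-2-(4-methoxyphenyl)-4H-chromen-4-one
Product: 3 5,7-bis(benzyloxy)-8-iodo-2-(4-methoxyphenyl)-4H-chromen-4-one
Conditions: NIS (1.05 equiv), CF3CO2H (cat.), CH2Cl2/MeCN, 0 °C to 25 °C
Reagents that add atoms: N-iodosuccinimide, O=C1CCC(=O)N1I
Why: Electrophilic aromatic iodination of the phloroglucinol-type ring A; 5-O-alkylated 5,7-dioxygenated flavones are expected to be iodinated at C8 and not at C6 (which lies between two benzyloxy groups), and ring B is deactivated by the pyranone.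

Step 3
Reactants: 3 5,7-bis(benzyloxy)-8-iodo-2-(4-methoxyphenyl)-4H-chromen-4-one, 4 (2-bromo-5-methoxyphenyl)boronic acid
Product: 5 5,7-bis(benzyloxy)-8-(2-bromo-5-methoxyphenyl)-2-(4-methoxyphenyl)-4H-chromen-4-one
Conditions: Pd(PPh3)4 (5 mol %), K2CO3 (3 equiv), DME/H2O 4:1, 85 °C
Reagents that add atoms: none
Why: Suzuki–Miyaura coupling; with a triphenylphosphine catalyst, oxidative addition into the C–I bond of 3 should be much faster than into the electron-rich C–Br bond para to methoxy, so the bromide survives as the handle for step 5.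

Step 4
Reactants: 6 1-[2,4-bis(benzyloxy)-6-hydroxyphenyl]ethan-1-one
Product: 8 5,7-bis(benzyloxy)-4H-chromen-4-one, via enaminone 7 (not isolated)
Conditions: Me2NCH(OMe)2, toluene, 100 °C; then conc. HCl, CH2Cl2, 40 °C
Reagents that add atoms: N,N-dimethylformamide dimethyl acetal, COC(OC)N(C)C
Why: Enaminone route to chromones: condensation of the methyl ketone with the amide acetal gives the E-enaminone, and acid-mediated intramolecular oxa-Michael addition of the phenol with loss of dimethylamine closes the pyranone.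

Step 5
Reactants: 8 5,7-bis(benzyloxy)-4H-chromen-4-one, 5 5,7-bis(benzyloxy)-8-(2-bromo-5-methoxyphenyl)-2-(4-methoxyphenyl)-4H-chromen-4-one
Product: 10 5,7-bis(benzyloxy)-8-{2-[5,7-bis(benzyloxy)-4-oxo-4H-chromen-2-yl]-5-methoxyphenyl}-2-(4-methoxyphenyl)-4H-chromen-4-one, via bis(chromon-2-yl)zinc 9 (not isolated)
Conditions: 8 (1.5 equiv), TMP2Zn·2MgCl2·2LiCl (0.8 equiv; TMP = 2,2,6,6-tetramethylpiperidide), THF, −30 °C to 25 °C; then 5 (1.0 equiv), Pd(OAc)2 (5 mol %), SPhos (10 mol %), 60 °C
Reagents that add atoms: none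
Why: The hindered amide base should deprotonate chromone 8 at C2, the carbon next to ring oxygen O1, whose C–H is acidified when MgCl2 binds the C4 carbonyl (chelated by the peri 5-benzyloxy oxygen), giving diorganozinc 9; oxidative addition of zerovalent palladium (formed from Pd(OAc)2 and SPhos) into the C–Br bond of 5, transmetalation from zinc and reductive elimination then forge the C2–C1' bond. The closest known reaction type is the Lewis acid-triggered C2 zincation of chromones with TMP-zinc bases followed by Negishi cross-coupling, which is established for simple flavones. No ring is closed and no stereocentre is formed; the tri-ortho-substituted C8–C2' axis arises without control, as the target demands none. The step needs C2 over C3 metalation of 8, which the MgCl2 content of the base should secure (the known switch between C3 and C2 zincation of chromones), and coupling only at the single C–Br bond of 5, whose flavone C3–H stays untouched because the base is consumed before 5 is added. The bulky electron-rich biarylphosphine is chosen because the bromide is ortho to the flavonyl group and para to methoxy, and the organozinc tolerates the vinylogous ester carbonyls, benzyl ethers and methyl ethers of both partners.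

Step 6
Reactants: 10 5,7-bis(benzyloxy)-8-{2-[5,7-bis(benzyloxy)-4-oxo-4H-chromen-2-yl]-5-methoxyphenyl}-2-(4-methoxyphenyl)-4H-chromen-4-one
Product: 11 5,7-dihydroxy-8-[2-(5,7-dihydroxy-4-oxo-4H-chromen-2-yl)-5-methoxyphenyl]-2-(4-methoxyphenyl)-4H-chromen-4-one (CNP0394081.0)
Conditions: H2 (1 atm), 10% Pd/C, THF/MeOH 1:1, 25 °C
Reagents that add atoms: none
Why: Catalytic hydrogenolysis should cleave the four benzyl aryl ethers while the two aryl methyl ethers are inert and the aryl-conjugated C2=C3 bonds of both flavones resist reduction under these mild conditions.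

**Compound list**

1 | acacetin, 5,7-dihydroxy-2-(4-methoxyphenyl)-4H-chromen-4-one | COc1ccc(-c2cc(=O)c3c(O)cc(O)cc3o2)cc1 | starting material
2 | 5,7-bis(benzyloxy)-2-(4-methoxyphenyl)-4H-chromen-4-one | COc1ccc(-c2cc(=O)c3c(OCc4ccccc4)cc(OCc4ccccc4)cc3o2)cc1 | intermediate
3 | 5,7-bis(benzyloxy)-8-iodo-2-(4-methoxyphenyl)-4H-chromen-4-one | COc1ccc(-c2cc(=O)c3c(OCc4ccccc4)cc(OCc4ccccc4)c(I)c3o2)cc1 | intermediate
4 | (2-bromo-5-methoxyphenyl)boronic acid | COc1ccc(Br)c(B(O)O)c1 | starting material
5 | 5,7-bis(benzyloxy)-8-(2-bromo-5-methoxyphenyl)-2-(4-methoxyphenyl)-4H-chromen-4-one | COc1ccc(-c2cc(=O)c3c(OCc4ccccc4)cc(OCc4ccccc4)c(-c4cc(OC)ccc4Br)c3o2)cc1 | intermediate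
6 | 1-[2,4-bis(benzyloxy)-6-hydroxyphenyl]ethan-1-one | CC(=O)c1c(O)cc(OCc2ccccc2)cc1OCc1ccccc1 | starting material
7 | (E)-1-[2,4-bis(benzyloxy)-6-hydroxyphenyl]-3-(dimethylamino)prop-2-en-1-one | CN(C)/C=C/C(=O)c1c(O)cc(OCc2ccccc2)cc1OCc1ccccc1 | intermediate
8 | 5,7-bis(benzyloxy)-4H-chromen-4-one | O=c1ccoc2cc(OCc3ccccc3)cc(OCc3ccccc3)c12 | intermediate
9 | bis[5,7-bis(benzyloxy)-4-oxo-4H-chromen-2-yl]zinc (MgCl2/LiCl complex in THF) | O=c1cc([Zn]c2cc(=O)c3c(OCc4ccccc4)cc(OCc4ccccc4)cc3o2)oc2cc(OCc3ccccc3)cc(OCc3ccccc3)c12 | intermediate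
10 | 5,7-bis(benzyloxy)-8-{2-[5,7-bis(benzyloxy)-4-oxo-4H-chromen-2-yl]-5-methoxyphenyl}-2-(4-methoxyphenyl)-4H-chromen-4-one | COc1ccc(-c2cc(=O)c3c(OCc4ccccc4)cc(OCc4ccccc4)c(-c4cc(OC)ccc4-c4cc(=O)c5c(OCc6ccccc6)cc(OCc6ccccc6)cc5o4)c3o2)cc1 | intermediate
11 | 5,7-dihydroxy-8-[2-(5,7-dihydroxy-4-oxo-4H-chromen-2-yl)-5-methoxyphenyl]-2-(4-methoxyphenyl)-4H-chromen-4-one | COc1ccc(-c2cc(=O)c3c(O)cc(O)c(-c4cc(OC)ccc4-c4cc(=O)c5c(O)cc(O)cc5o4)c3o2)cc1 | target

**Count**

Total steps: 6. Longest linear sequence: 5 steps (steps 1, 2, 3, 5, 6); step 4 runs in parallel.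

**Steps most likely to fail**

Step 5. Oxidative addition and transmetalation at the hindered, electron-rich, ortho-substituted bromide may be too slow, so that protonation or homocoupling of the zinc reagent wins; metalation of the chromone may also stray to C3. The fallback sets out from 5 and comes back at 10. Miyaura borylation of 5 (B2pin2, Pd(dppf)Cl2, KOAc, dioxane, 90 °C) would give the pinacol boronate 5,7-bis(benzyloxy)-8-[5-methoxy-2-(4,4,5,5-tetramethyl-1,3,2-dioxaborolan-2-yl)phenyl]-2-(4-methoxyphenyl)-4H-chromen-4-one F1. Rhodium-catalysed conjugate addition of F1 to chromone 8 ([Rh(OH)(cod)]2, KOH, dioxane/H2O, 60 °C) would give the flavanone 5,7-bis(benzyloxy)-8-{2-[5,7-bis(benzyloxy)-4-oxochroman-2-yl]-5-methoxyphenyl}-2-(4-methoxyphenyl)-4H-chromen-4-one F2 as a mixture of stereoisomers at the new C2 centre. Dehydrogenation with DDQ in dioxane at 100 °C would erase that centre and return to 10.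

Step 3. Oxidative addition into the C–Br bond of 4 or of the product may compete, leading to oligomerisation, and the ortho-substituted boronic acid may protodeboronate before it couples at the hindered C8 position. The fallback sets out from 3 and comes back at 10. Suzuki–Miyaura coupling of 3 with purchased (2-hydroxy-5-methoxyphenyl)boronic acid (Pd(PPh3)4, K2CO3, DME/H2O, 85 °C), which has no competing carbon–halogen bond, would give the phenol 5,7-bis(benzyloxy)-8-(2-hydroxy-5-methoxyphenyl)-2-(4-methoxyphenyl)-4H-chromen-4-one F3. Triflation (Tf2O, pyridine, CH2Cl2, 0 °C) would give the aryl triflate 2-[5,7-bis(benzyloxy)-2-(4-methoxyphenyl)-4-oxo-4H-chromen-8-yl]-4-methoxyphenyl trifluoromethanesulfonate F4. F4 would take the place of 5 in the coupling with zinc reagent 9 (Pd(OAc)2, SPhos, THF, 60 °C) and so reach 10.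

Step 2. Site selectivity of the electrophilic iodination may be lost, with attack at C6 or twofold iodination. The fallback sets out from 6 and comes back at 3. Iodination of 6 ortho to its only free phenol (NIS, CH2Cl2/MeCN, 25 °C) would give 1-[4,6-bis(benzyloxy)-2-hydroxy-3-iodophenyl]ethan-1-one F5. Claisen–Schmidt condensation with 4-methoxybenzaldehyde (KOH, EtOH, 25 °C) would give the chalcone (E)-1-[4,6-bis(benzyloxy)-2-hydroxy-3-iodophenyl]-3-(4-methoxyphenyl)prop-2-en-1-one F6. Oxidative cyclisation (I2 cat., DMSO, 120 °C) through that same phenol oxygen would place the iodine at C8 by construction and give 3.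

**Further compounds**

F1 | step 5 | 5,7-bis(benzyloxy)-8-[5-methoxy-2-(4,4,5,5-tetramethyl-1,3,2-dioxaborolan-2-yl)phenyl]-2-(4-methoxyphenyl)-4H-chromen-4-one | COc1ccc(-c2cc(=O)c3c(OCc4ccccc4)cc(OCc4ccccc4)c(-c4cc(OC)ccc4B4OC(C)(C)C(C)(C)O4)c3o2)cc1
F2 | step 5 | 5,7-bis(benzyloxy)-8-{2-[5,7-bis(benzyloxy)-4-oxochroman-2-yl]-5-methoxyphenyl}-2-(4-methoxyphenyl)-4H-chromen-4-one (2RS, mixture of stereoisomers) | COc1ccc(-c2cc(=O)c3c(OCc4ccccc4)cc(OCc4ccccc4)c(-c4cc(OC)ccc4C4CC(=O)c5c(OCc6ccccc6)cc(OCc6ccccc6)cc5O4)c3o2)cc1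
F3 | step 3 | 5,7-bis(benzyloxy)-8-(2-hydroxy-5-methoxyphenyl)-2-(4-methoxyphenyl)-4H-chromen-4-one | COc1ccc(-c2cc(=O)c3c(OCc4ccccc4)cc(OCc4ccccc4)c(-c4cc(OC)ccc4O)c3o2)cc1
F4 | step 3 | 2-[5,7-bis(benzyloxy)-2-(4-methoxyphenyl)-4-oxo-4H-chromen-8-yl]-4-methoxyphenyl trifluoromethanesulfonate | COc1ccc(-c2cc(=O)c3c(OCc4ccccc4)cc(OCc4ccccc4)c(-c4cc(OC)ccc4OS(=O)(=O)C(F)(F)F)c3o2)cc1
F5 | step 2 | 1-[4,6-bis(benzyloxy)-2-hydroxy-3-iodophenyl]ethan-1-one | CC(=O)c1c(O)c(I)c(OCc2ccccc2)cc1OCc1ccccc1
F6 | step 2 | (E)-1-[4,6-bis(benzyloxy)-2-hydroxy-3-iodophenyl]-3-(4-methoxyphenyl)prop-2-en-1-one | COc1ccc(/C=C/C(=O)c2c(O)c(I)c(OCc3ccccc3)cc2OCc2ccccc2)cc1
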